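common to all: starting complex 0.020 M
- Monday's: incoming ligand 0.25 equiv; leaving ligand 2 equiv; protic impurity 10 mM; run made earlier
- Friday's: incoming ligand 1 equiv; leaving ligand 2 equiv; protic impurity 10 mM; run made earlier
- flask: incoming ligand 0.500 equiv; leaving ligand 2.00 equiv; protic impurity 10.0 mM; time 50 h

- Monday's (time / h: complex with one exchanged / %): 3.00: 14; 10.0: 11; 20.0: 12; 25.0: 12; 40.0: 13; 48.0: 11
- Friday's (time / h: complex with one exchanged / %): 8.00: 33; 15.0: 32; 25.0: 35; 30.0: 33; 40.0: 33; 48.0: 32

(each reading ± 1.5 percentage points)

- the numbers in the tables scatter by 1.5 percentage points (one standard deviation)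

* equivalents of incoming ligand to starting complex, everything else as given, that leave most complex with one exchanged at 50 h
* the amount of complex with one exchanged then, in percent of the starting complex charged
* the amount of complex with one exchanged with the amounts as given

A small charge of incoming ligand, 0.25 equiv in Monday's run, holds a mean of 12.2 % of complex with one exchanged, while Friday's 1 equiv holds 33.0 %. Both runs lie flat from their first readings, and the readings cannot say whether that marks an equilibrium or a spent reagent. A measure that needs neither view is the yield per equivalent, the plateau share divided by the equivalents of incoming ligand charged: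

Monday: 0.487
Friday: 0.330

Carrying Monday's value to the flask's 0.500 equiv gives 24.3 %, but Friday's yield per equivalent is lower than Monday's, so plain proportion is doubtful. A better estimate lets the yield fall in a straight line, with a fall per added equivalent of 0.209. Two means force any line, but the scatter of Monday's mean, 0.61 percentage points, amounts to 0.0244 of yield per equivalent, less than the gap of 0.157. With e the equivalents charged:

[complex with one exchanged]/0.020 M = e·(a − b·e), a = 0.539

flask: 21.7 %
peak of this curve: e = 1.29, share 34.8 %

That peak lies beyond Friday's charge, so it is an extrapolation, yet it is the reckoning to commit to.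

The forecast differs on the peak. It holds that “they sit at equilibrium and nothing decays” and gives 20.5 % (18.5 % to 22.5 %) for the flask, with a peak of 49 % (43 % to 58 %) at 3.6 equiv (2.6 equiv to 5.5 equiv).

The flask gives 22.1 %, and the peak is 35.6 % at 1.34 equiv.

    complex with one exchanged + incoming ligand ⇌ leaving ligand + complex with two exchanged (K = 0.960, k = 0.00860 /M/s)
    starting complex + incoming ligand ⇌ leaving ligand + complex with one exchanged (K = 1.70, k = 0.0100 /M/s)
    complex with one exchanged ⇌ isomer of the product (K = 0.260, k = 2.10 × 10⁻⁵ /s)
    leaving ligand → by-product carried off (k = 8.90 × 10⁻⁵ /s)
    protic impurity + incoming ligand → quenched reagent (k = 0.00290 /M/s)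

In the flask the incoming ligand has a half-life of 1.2 h at 2.43 h by the forward rate of its step with starting complex alone, short against the 50 h, and this limiting reagent ends at 0 % of its charge, with 73 % of the protic impurity remaining. The flask's yield per equivalent is 0.442 against 0.435 on the line, and at 2.00 equiv of incoming ligand the line gives 24.2 % where that neighbour holds 26.2 %.

The earlier runs and the new flask were generated by integration from invented constants.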